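**Strategy.** The seven-membered ring of the hydroazulene (C1 methyl-bearing fusion carbon, C5 fusion CH, C6 carbinol, C7=C8(Me), C9 ketone, C10) is cut at C7–C8 and C1–C10. This exposes a C8–C9–C10 unit oxygenated at C9 and a C7–C6–C5–C1 unit that is a 2-vinyl-3-methylcyclopentene, i.e. a siloxyvinyl carbene plus a diene. A chiral dirhodium catalyst cyclopropanates the vinyl group; the resulting cis-divinylcyclopropane undergoes Cope ring expansion, forming the seven-membered ring and the quaternary C1 in one operation. The precursors are an enantiopure silyl-protected 3-methyl-2-vinylcyclopent-2-enol and methyl 2-diazo-3-siloxybut-3-enoate.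

Key step: step 7

Labels and conventions: C1 = methyl-bearing quaternary fusion carbon; C2, C3 = cyclopentane CH2; C4 = oxygen-bearing cyclopentane carbon; C5 = fusion CH; C6 = carbinol carbon; C7, C8, C9 (carbonyl carbon) and C10 (CH2) complete the seven-membered ring. β is the face carrying the C1 methyl, α the other face. The target is 1R,4R,5S,6S: C1 methyl β, C4 oxygen β (isopropyl α), H5 α, C6 hydroxyl α. Compounds 16, 17, 20–22, 26 and 27 are carried as mixtures at C8 (or as enols); this has no consequence because C8 becomes sp2 in step 18.

Assumption: the hands of the oxazaborolidine and of the dirhodium catalyst are assigned from the accepted models (α-bromo enone reduction; cyclopropanation of a monosubstituted alkene by a donor/acceptor carbenoid); should a trial show the opposite sense, the mirror-image catalyst is used and nothing else changes.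

Step 1
Reactants: 1 3-methylcyclopent-2-en-1-one
Product: 3 2-bromo-3-methylcyclopent-2-en-1-one, via dibromo ketone 2 (not isolated)
Conditions: Br2, CH2Cl2, 0 °C; then Et3N, 0 °C to rt
Reagents that add atoms: bromine, BrBr
Why: Bromination–dehydrobromination: bromine adds across the enone alkene and triethylamine removes HBr by E1cB elimination through the acidic C2 hydrogen, which should return the conjugated enone with bromine on the α-carbon.

Step 2
Reactants: 3 2-bromo-3-methylcyclopent-2-en-1-one
Product: 4 (S)-2-bromo-3-methylcyclopent-2-en-1-ol
Conditions: (R)-2-methyl-CBS-oxazaborolidine (10 mol%), BH3·SMe2, THF, −20 °C; MeOH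
Reagents that add atoms: none
Why: Corey–Bakshi–Shibata reduction, in which the bromoalkenyl carbon acts as the large substituent and the ring CH2 as the small one, so the (R)-oxazaborolidine should direct hydride to the carbonyl face that gives the (S)-allylic alcohol, with 1,2-reduction only and the C–Br bond left alone.

Step 3
Reactants: 4 (S)-2-bromo-3-methylcyclopent-2-en-1-ol
Product: 5 (S)-[(2-bromo-3-methylcyclopent-2-en-1-yl)oxy]triethylsilane
Conditions: Et3SiCl, imidazole, DMF, 0 °C to rt
Reagents that add atoms: chlorotriethylsilane, CC[Si](Cl)(CC)CC
Why: Silyl ether formation with a silyl chloride and imidazole; the triethylsilyl group should survive cross-coupling, carbenoid chemistry and hydroboration and can later be removed beside a tert-butyldimethylsilyl ether.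

Step 4
Reactants: 5 (S)-[(2-bromo-3-methylcyclopent-2-en-1-yl)oxy]triethylsilane; 6 vinylboronic acid pinacol ester
Product: 7 (S)-triethyl[(3-methyl-2-vinylcyclopent-2-en-1-yl)oxy]silane
Conditions: Pd(dppf)Cl2 (5 mol%), K3PO4, THF/H2O, 60 °C
Reagents that add atoms: none
Why: Suzuki–Miyaura coupling of an alkenyl bromide with a vinylboronate under mildly basic aqueous conditions that the silyl ether tolerates; no stereocentre is touched, and the diene should be kept cold and used promptly because 2-vinylcycloalkenes dimerise.

Step 5
Reactants: 8 methyl acetoacetate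
Product: 9 methyl 2-diazo-3-oxobutanoate
Conditions: 4-acetamidobenzenesulfonyl azide, Et3N, MeCN, 0 °C to rt
Reagents that add atoms: 4-acetamidobenzenesulfonyl azide, CC(=O)Nc1ccc(cc1)S(=O)(=O)N=[N+]=[N-]
Why: Regitz diazo transfer from a sulfonyl azide to the activated methylene of the β-keto ester.

Step 6
Reactants: 9 methyl 2-diazo-3-oxobutanoate
Product: 10 methyl 3-(tert-butyldimethylsilyloxy)-2-diazobut-3-enoate
Conditions: TBSOTf, Et3N, CH2Cl2, 0 °C
Reagents that add atoms: tert-butyldimethylsilyl triflate, CC(C)(C)[Si](C)(C)OS(=O)(=O)C(F)(F)F
Why: Enol silylation: the acetyl group is enolised by triethylamine in the presence of the silyl triflate and trapped on oxygen, which should give the 2-siloxyvinyl diazoacetate that serves as the three-carbon carbenoid precursor.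

Step 7
Reactants: 7 (S)-triethyl[(3-methyl-2-vinylcyclopent-2-en-1-yl)oxy]silane; 10 methyl 3-(tert-butyldimethylsilyloxy)-2-diazobut-3-enoate
Product: 12 hydroazulene 1,4-diene (C1 methyl β; C4 OSiEt3 β; C5=C6; C8(CO2Me)=C9(OTBS)), via cis-divinylcyclopropane 11 (not isolated)
Conditions: Rh2(S-PTAD)4 (1 mol%), 2,2-dimethylbutane, −20 °C to rt, slow addition of 10 (1.5 equiv); then toluene, 80 °C
Reagents that add atoms: none
Why: The dirhodium tetracarboxylate decomposes 10 to a donor/acceptor siloxyvinyl carbenoid whose carbene carbon C8 adds across the monosubstituted vinyl group C6=C7 of 7 with the siloxyvinyl group cis to the cyclopentenyl group, and the cis-divinylcyclopropane 11 then undergoes a boat [3,3] shift that forms C1–C10 and breaks C6–C8; this tandem cyclopropanation/Cope rearrangement is the known formal [4+3] cycloaddition of siloxyvinyl diazoacetates with dienes, which extends to dienes whose reacting terminus is disubstituted. The three-membered ring (C6, C7, C8) closes by concerted carbene transfer to the alkene, and the seven-membered ring arises when this cyclopropane expands in the sigmatropic step (new ring bonds C7–C8 and C1–C10), i.e. by annulation onto the preformed cyclopentene and not by closing an open chain. The configuration of the cyclopropane is fixed by the chiral carboxylate ligands, and the stereospecific boat transition state relays it to the quaternary C1, the only new stereocentre that remains in 12 (methyl β, cis to the C4 silyloxy group). With this hand of catalyst the siloxyvinyl terminus reaches the cyclopentene face anti to the C4 silyloxy group, so the resident centre should not oppose the rearrangement. Three selectivities are required: reaction at the terminal vinyl group and not at the tetrasubstituted ring alkene or at C–H bonds (secured by the bulk of the carbenoid), a cis relationship of the two alkenyl groups on the cyclopropane (the normal outcome for donor/acceptor carbenoids, which place the donor cis to the alkene substituent), and attack on a single face of the vinyl group (imposed by the catalyst). The ring methyl lies cis on the reacting terminus and retards the Cope step, which is why the mixture is warmed at the end, while the strain energy of the three-membered ring drives formation of the congested quaternary carbon.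

Step 8
Reactants: 12 hydroazulene 1,4-diene
Product: 14 C6 alcohol (C6 OH α; H5 α; trans-fused), via C6 alkylborane 13 (not isolated)
Conditions: BH3·THF, THF, 0 °C to rt; then NaBO3·4H2O, H2O, rt
Reagents that add atoms: sodium perborate (supplies the hydroxyl oxygen), [Na+].[Na+].O[B-]1(O)OO[B-](O)(O)OO1
Why: Hydroboration–oxidation: borane adds syn across the trisubstituted C5=C6 alkene with boron on the less substituted C6 and from the α face, because the β face is blocked at both allylic carbons by the C1 methyl and the C4 silyloxy group, so H5 and the C6 oxygen should both end up α (trans ring fusion) after perborate oxidation with retention, while the tetrasubstituted ester-conjugated enol ether alkene and the methyl ester are too deactivated to react at 0 °C.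

Step 9
Reactants: 14 C6 alcohol
Product: 15 C6 tert-butyldimethylsilyl ether (C4 OSiEt3 and the silyl enol ether retained)
Conditions: TBSOTf, 2,6-lutidine, CH2Cl2, −78 to 0 °C
Reagents that add atoms: tert-butyldimethylsilyl triflate, CC(C)(C)[Si](C)(C)OS(=O)(=O)C(F)(F)F
Why: Silylation of a hindered secondary alcohol with a silyl triflate and a hindered pyridine base, conditions under which the silyl enol ether and the triethylsilyl ether are stable.

Step 10
Reactants: 15 C6 tert-butyldimethylsilyl ether
Product: 16 C4 alcohol with methyl β-keto ester (C4 OH β; C6 OTBS α)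
Conditions: HF·pyridine, pyridine, THF, 0 °C to rt
Reagents that add atoms: none
Why: Selective desilylation with pyridine-buffered HF: the triethylsilyl ether and the silyl enol ether (whose leaving group is a stabilised β-keto ester enolate) are cleaved much faster than the hindered secondary tert-butyldimethylsilyl ether, and the liberated enol tautomerises to the β-keto ester.

Step 11
Reactants: 16 C4 alcohol with methyl β-keto ester
Product: 17 C4 ketone with methyl β-keto ester and C6 OTBS
Conditions: Dess–Martin periodinane (1.2 equiv), NaHCO3, CH2Cl2, 0 °C to rt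
Reagents that add atoms: none
Why: Dess–Martin oxidation of the secondary C4 alcohol under bicarbonate buffering, mild enough to spare the β-keto ester and to avoid enolisation toward C5, so that neither β-elimination of the C6 silyloxy group nor epimerisation of C5 should occur; the ketone is used without delay.

Step 12
Reactants: 17 C4 ketone with methyl β-keto ester; 18 isopropylmagnesium chloride
Product: 20 C4 tertiary alcohol (OH β; isopropyl α), via chloromagnesium enolate 19 (not isolated)
Conditions: iPrMgCl (4 equiv), CeCl3 (4 equiv, dried), THF, −78 to −20 °C; aq NH4Cl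
Reagents that add atoms: none
Why: Organocerium 1,2-addition: the first equivalent of reagent deprotonates the acidic β-keto ester so that its enolate shields C9 and the ester, and the weakly basic, oxophilic isopropylcerium species then adds to the C4 ketone from the α face, opposite the pseudoaxial β methyl on C1 and away from the C5–C6 bond, which should give the β tertiary alcohol with the isopropyl group α.

Step 13
Reactants: 20 C4 tertiary alcohol
Product: 21 allyl β-keto ester
Conditions: allyl alcohol (excess), DMAP (0.3 equiv), 4 Å molecular sieves, toluene, 100 °C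
Reagents that add atoms: allyl alcohol, C=CCO
Why: Transesterification of an enolisable β-keto ester, which runs through the acylketene or acylpyridinium pathway open only to β-keto esters, so the methyl ester is exchanged for the allyl ester while the tertiary alcohol and the silyl ether stay untouched.

Step 14
Reactants: 21 allyl β-keto ester
Product: 22 allyl α-methyl β-keto ester (C8 quaternary)
Conditions: MeI, K2CO3, acetone, rt
Reagents that add atoms: iodomethane, CI
Why: C-Alkylation of the β-keto ester enolate with iodomethane under mild carbonate conditions, which installs the C8 methyl group; the configuration of the new quaternary C8 is left undefined because it is erased in step 18.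

Step 15
Reactants: 23 4-hydroxybenzoic acid
Product: 24 tert-butyldimethylsilyl 4-(tert-butyldimethylsilyloxy)benzoate
Conditions: TBSCl (2.3 equiv), imidazole, DMF, rt
Reagents that add atoms: tert-butyldimethylsilyl chloride, CC(C)(C)[Si](C)(C)Cl
Why: Silylation of both the phenol and the carboxylic acid with excess silyl chloride and imidazole.

Step 16
Reactants: 24 tert-butyldimethylsilyl 4-(tert-butyldimethylsilyloxy)benzoate
Product: 25 4-(tert-butyldimethylsilyloxy)benzoyl chloride
Conditions: (COCl)2, DMF (cat.), CH2Cl2, 0 °C to rt
Reagents that add atoms: oxalyl chloride, O=C(Cl)C(=O)Cl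
Why: Direct conversion of a silyl ester into the acid chloride by chloroiminium activation, which releases the silyl chloride and no HCl and therefore spares the aryl silyl ether.

Step 17
Reactants: 22 allyl α-methyl β-keto ester; 25 4-(tert-butyldimethylsilyloxy)benzoyl chloride
Product: 27 tertiary 4-(tert-butyldimethylsilyloxy)benzoate at C4, via lithium alkoxide 26 (not isolated)
Conditions: LiN(SiMe3)2 (1.05 equiv), THF, −78 °C; then 25 (1.5 equiv), DMAP (cat.), −78 to 0 °C
Reagents that add atoms: none
Why: Acylation of a preformed tertiary lithium alkoxide with an acid chloride: O–H deprotonation by the amide base at −78 °C is much faster than enolisation of the hindered C9 ketone (C8 is quaternary, C10 is neopentylic), and the alkoxide should take up the aroyl chloride with DMAP as acyl-transfer catalyst.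

Step 18
Reactants: 27 tertiary aryl ester
Product: 28 bis-silyl ether of the target (C7=C8 enone)
Conditions: Pd(OAc)2 (10 mol%), PPh3 (10 mol%), MeCN, 80 °C
Reagents that add atoms: none
Why: Tsuji decarboxylation–dehydrogenation: zerovalent palladium formed in situ ionises the allyl ester, CO2 is lost, and the palladium enolate undergoes β-hydride elimination toward C7 (favoured in acetonitrile with little phosphine), which should give the conjugated C7=C8 enone bearing the C8 methyl and release propene while the tertiary ester and both silyl ethers stay intact.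

Step 19
Reactants: 28 bis-silyl ether of the target
Product: 29 target CNP0153637.1
Conditions: HF·pyridine, pyridine, THF, 0 °C to rt
Reagents that add atoms: none
Why: Global desilylation with pyridine-buffered HF, which cleaves the aryl and the secondary alkyl silyl ether without generating an alkoxide, so that neither transfer of the aroyl group from the C4 oxygen to the C6 oxygen nor base-induced isomerisation of the γ-hydroxy enone should occur.

**Compound list**

1 | 3-methylcyclopent-2-en-1-one | CC1=CC(=O)CC1 | starting material
2 | 2,3-dibromo-3-methylcyclopentan-1-one (racemic) | CC1(Br)CCC(=O)C1Br | intermediate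
3 | 2-bromo-3-methylcyclopent-2-en-1-one | CC1=C(Br)C(=O)CC1 | intermediate
4 | (S)-2-bromo-3-methylcyclopent-2-en-1-ol | BrC1=C(C)CC[C@@H]1O | intermediate
5 | (S)-[(2-bromo-3-methylcyclopent-2-en-1-yl)oxy]triethylsilane | BrC1=C(C)CC[C@@H]1O[Si](CC)(CC)CC | intermediate
6 | vinylboronic acid pinacol ester | C=CB1OC(C)(C)C(C)(C)O1 | starting material
7 | (S)-triethyl[(3-methyl-2-vinylcyclopent-2-en-1-yl)oxy]silane | C=CC1=C(C)CC[C@@H]1O[Si](CC)(CC)CC | intermediate
8 | methyl acetoacetate | COC(=O)CC(C)=O | starting material
9 | methyl 2-diazo-3-oxobutanoate | COC(=O)C(=[N+]=[N-])C(C)=O | intermediate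
10 | methyl 3-(tert-butyldimethylsilyloxy)-2-diazobut-3-enoate | COC(=O)C(=[N+]=[N-])C(=C)O[Si](C)(C)C(C)(C)C | intermediate
11 | methyl (1R,2S)-1-[1-(tert-butyldimethylsilyloxy)vinyl]-2-[(5S)-2-methyl-5-(triethylsilyloxy)cyclopent-1-en-1-yl]cyclopropane-1-carboxylate (alkenyl groups cis) | COC(=O)[C@]1(C(=C)O[Si](C)(C)C(C)(C)C)C[C@H]1C1=C(C)CC[C@@H]1O[Si](CC)(CC)CC | intermediate
12 | hydroazulene 1,4-diene: C1 methyl β, C4 OSiEt3 β, C5=C6, C8(CO2Me)=C9(OTBS) | COC(=O)C1CC=C2[C@](C)(CC[C@@H]2O[Si](CC)(CC)CC)CC=1O[Si](C)(C)C(C)(C)C | intermediate
13 | C6 alkylborane of 12 (BH2 α on C6, H5 α) | COC(=O)C1C[C@H](B)[C@@H]2[C@](C)(CC[C@@H]2O[Si](CC)(CC)CC)CC=1O[Si](C)(C)C(C)(C)C | intermediate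
14 | trans-fused C6 alcohol (C6 OH α, H5 α, C4 OSiEt3 β, C8=C9 silyl enol ether) | COC(=O)C1C[C@H](O)[C@@H]2[C@](C)(CC[C@@H]2O[Si](CC)(CC)CC)CC=1O[Si](C)(C)C(C)(C)C | intermediate
15 | C6 tert-butyldimethylsilyl ether of 14 | COC(=O)C1C[C@H](O[Si](C)(C)C(C)(C)C)[C@@H]2[C@](C)(CC[C@@H]2O[Si](CC)(CC)CC)CC=1O[Si](C)(C)C(C)(C)C | intermediate
16 | C4 alcohol (β) with methyl β-keto ester at C8/C9 and C6 OTBS (α) | COC(=O)C1C[C@H](O[Si](C)(C)C(C)(C)C)[C@@H]2[C@](C)(CC[C@@H]2O)CC1=O | intermediate
17 | C4 ketone with methyl β-keto ester and C6 OTBS | COC(=O)C1C[C@H](O[Si](C)(C)C(C)(C)C)[C@@H]2[C@](C)(CCC2=O)CC1=O | intermediate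
18 | isopropylmagnesium chloride | CC(C)[Mg]Cl | starting material
19 | chloromagnesium enolate of the β-keto ester of 17 | COC(=O)C1C[C@H](O[Si](C)(C)C(C)(C)C)[C@@H]2[C@](C)(CCC2=O)CC=1O[Mg]Cl | intermediate
20 | C4 tertiary alcohol (OH β, isopropyl α) with methyl β-keto ester | COC(=O)C1C[C@H](O[Si](C)(C)C(C)(C)C)[C@@H]2[C@](C)(CC[C@@]2(O)C(C)C)CC1=O | intermediate
21 | allyl β-keto ester corresponding to 20 | C=CCOC(=O)C1C[C@H](O[Si](C)(C)C(C)(C)C)[C@@H]2[C@](C)(CC[C@@]2(O)C(C)C)CC1=O | intermediate
22 | allyl α-methyl β-keto ester (C8 quaternary) | C=CCOC(=O)C1(C)C[C@H](O[Si](C)(C)C(C)(C)C)[C@@H]2[C@](C)(CC[C@@]2(O)C(C)C)CC1=O | intermediate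
23 | 4-hydroxybenzoic acid | OC(=O)c1ccc(O)cc1 | starting material
24 | tert-butyldimethylsilyl 4-(tert-butyldimethylsilyloxy)benzoate | CC(C)(C)[Si](C)(C)OC(=O)c1ccc(O[Si](C)(C)C(C)(C)C)cc1 | intermediate
25 | 4-(tert-butyldimethylsilyloxy)benzoyl chloride | O=C(Cl)c1ccc(O[Si](C)(C)C(C)(C)C)cc1 | intermediate
26 | lithium alkoxide of 22 | C=CCOC(=O)C1(C)C[C@H](O[Si](C)(C)C(C)(C)C)[C@@H]2[C@](C)(CC[C@@]2(O[Li])C(C)C)CC1=O | intermediate
27 | tertiary 4-(tert-butyldimethylsilyloxy)benzoate of 22 | C=CCOC(=O)C1(C)C[C@H](O[Si](C)(C)C(C)(C)C)[C@@H]2[C@](C)(CC[C@@]2(OC(=O)c2ccc(O[Si](C)(C)C(C)(C)C)cc2)C(C)C)CC1=O | intermediate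
28 | bis(tert-butyldimethylsilyl) ether of the target (C7=C8 enone, C6 OTBS, aryl OTBS) | CC1=C[C@H](O[Si](C)(C)C(C)(C)C)[C@@H]2[C@](C)(CC[C@@]2(OC(=O)c2ccc(O[Si](C)(C)C(C)(C)C)cc2)C(C)C)CC1=O | intermediate
29 | CNP0153637.1 (1R,4R,5S,6S) | CC1=C[C@H](O)[C@@H]2[C@](C)(CC[C@@]2(OC(=O)c2ccc(O)cc2)C(C)C)CC1=O | target

**Step count.** Total: 19 steps. Longest linear sequence: 15 steps (steps 1–4, 7–14, 17–19); the diazo ester (steps 5, 6) and the acid chloride (steps 15, 16) are made in parallel.

**Steps most likely to fail**

Step 7. The sigmatropic step may stall at the cyclopropane because of the cis methyl on the reacting terminus, or the facial preference of the catalyst may be eroded by the resident C4 centre. The fallback sets out from 7 and 9 and comes back at 12. Diene 7 is cyclopropanated at its vinyl group with the acceptor/acceptor carbenoid from 9 (Rh2(esp)2, esp = α,α,α′,α′-tetramethyl-1,3-benzenedipropionate, CH2Cl2, rt) to give the acetyl cyclopropane F1 as a stereoisomer mixture. The acetyl group is then converted into the siloxyvinyl group (TBSOTf, Et3N, CH2Cl2, 0 °C) to give the siloxyvinyl cyclopropane F2, a stereoisomer mixture that contains 11. Heating in xylene at 140 °C should effect the silyl enol ether variant of the thermal divinylcyclopropane rearrangement: cis isomers rearrange, and trans isomers enter through one-centre epimerisation by reversible homolysis of the doubly stabilised C6–C8 bond. Facial selection then rests on the C4 silyloxy group, which favours the boat transition state on the cyclopentene face anti to it and hence 12; any C1 epimer would be removed by chromatography.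

Step 12. The secondary Grignard-derived reagent may reduce the ketone by β-hydride transfer or enolise it toward C5, with loss of the C6 silyloxy group or epimerisation at C5, and conversion may stay incomplete. The fallback sets out from 17 and comes back at 20. Isopropenylmagnesium bromide with CeCl3 (THF, −78 °C, excess, the β-keto ester again masked as its enolate) delivers a smaller sp2 nucleophile that cannot act as a hydride donor, giving the isopropenyl carbinol F3 by the same α-face attack. Hydroxyl-directed hydrogenation of the 1,1-disubstituted alkene (H2, [Ir(cod)(PCy3)(py)]PF6, CH2Cl2) then gives 20 without creating a stereocentre.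

Step 17. Acylation of the very hindered alkoxide may be slow, so that proton transfer from C10 and O-acylation of the resulting enolate compete. The fallback sets out from 22 and 25 and comes back at 27. It replaces alkoxide activation by dual Lewis acid/amine activation of an anhydride. Acid chloride 25 is converted into 4-(tert-butyldimethylsilyloxy)benzoic anhydride F4 (pyridine, 0.5 equiv H2O, CH2Cl2). Alcohol 22 is then treated with F4, MgBr2·OEt2 and iPr2NEt in CH2Cl2 at rt, conditions known to acylate tertiary alcohols without a strong base, so the C9 ketone is not enolised.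

**Further compounds**

F1 | step 7 | methyl 1-acetyl-2-[(5S)-2-methyl-5-(triethylsilyloxy)cyclopent-1-en-1-yl]cyclopropane-1-carboxylate (cyclopropane stereoisomers) | COC(=O)C1(C(C)=O)CC1C1=C(C)CC[C@@H]1O[Si](CC)(CC)CC
F2 | step 7 | methyl 1-[1-(tert-butyldimethylsilyloxy)vinyl]-2-[(5S)-2-methyl-5-(triethylsilyloxy)cyclopent-1-en-1-yl]cyclopropane-1-carboxylate (cyclopropane stereoisomers) | COC(=O)C1(C(=C)O[Si](C)(C)C(C)(C)C)CC1C1=C(C)CC[C@@H]1O[Si](CC)(CC)CC
F3 | step 12 | C4 isopropenyl tertiary alcohol (OH β) with methyl β-keto ester and C6 OTBS | COC(=O)C1C[C@H](O[Si](C)(C)C(C)(C)C)[C@@H]2[C@](C)(CC[C@@]2(O)C(C)=C)CC1=O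
F4 | step 17 | 4-(tert-butyldimethylsilyloxy)benzoic anhydride | CC(C)(C)[Si](C)(C)Oc1ccc(cc1)C(=O)OC(=O)c1ccc(O[Si](C)(C)C(C)(C)C)cc1
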